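The numbers were drawn at random within sensible limits.

Begin at early times, when L and G first meet and each X is still new.

    L + G → Q + X (k1 = 29.9 M⁻¹ min⁻¹, Ea1 = 46.0 kJ mol⁻¹)
    J + G → Q + Z (k2 = 87.4 M⁻¹ min⁻¹, Ea2 = 71.0 kJ mol⁻¹)
    Q + L → Q.L (k3 = 2.11 M⁻¹ min⁻¹, Ea3 = 66.0 kJ mol⁻¹)
    X + G → Q + J (k4 = 10.8 M⁻¹ min⁻¹, Ea4 = 86.0 kJ mol⁻¹)
    (constants at 110 °C)

the same everywhere: time 30 min
- larch: L 0.050 M; G 0.0650 M (fed, over 6.0 min); temperature 110 °C; all else is in the flask from the start; the feed brings no volume worth counting
- ash: L 0.050 M; G 0.0650 M (in portions, 2, over 6.0 min); temperature 110 °C; first portion at the start, last at 6.0 min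
- elm: L 0.050 M (fed, over 6.0 min); G 0.0650 M; temperature 110 °C; all else is in the flask from the start; the feed brings no volume worth counting
- birch: L 0.050 M; G 0.0650 M (fed, over 40 s); temperature 110 °C; all else is in the flask from the start; the feed brings no volume worth counting
- oak: L 0.050 M (fed, over 6.0 min); G 0.0650 M; the addition at 80 °C, then warmed to 110 °C; the feed brings no volume worth counting
- cedar: L 0.050 M; G 0.0650 M; everything together at the start at 80 °C, warmed to 110 °C at 6.0 min

- at 110 °C the constants are as listed, elsewhere as the activation energies make them

- which flask leads in amount of Q.L, in percent of the L charged ("all alike" within 1.5 percentage points) (larch / ash / elm / birch / oak / cedar / all alike)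
- how much Q.L is there at the end, in percent of the L charged: larch
- how much Q.L is there at the end, in percent of the L charged: ash
- how much Q.L is there at the end, in percent of the L charged: elm
- how much Q.L is there at the end, in percent of the L charged: birch
- how much Q.L is there at the end, in percent of the L charged: oak
- how much Q.L is there at the end, in percent of the L charged: cedar

Count G first. The flasks hold 1.30 G per L, against 3 per L for full exchange, so G is the limiting reagent. While G lasts, Q competes poorly for L. L that G never reaches meets Q instead, and each G used frees one Q, so [Q] nears the G charge. That gives L a lifetime near 7.29 min, shorter than the 30 min allowed, so this L ends as Q.L. Now look at X. J takes G with 87.4 M⁻¹ min⁻¹, faster than X does with 10.8 M⁻¹ min⁻¹, so treat the step from X to Z as one move costing 2 G.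

Divide the rate at which G takes X by the rate at which it takes L: [G] cancels, and [X] over [L] remains, multiplied by the ratio of the second exchange constant to the first, the selectivity factor 0.361. It says how strongly one X competes with one L for G. Plotted against L used, [X] rises to a peak, sf raised to the power sf over one minus sf, here 56.2% of the L charged. That top is flat, so replace [X] at the end of G by its peak. The balances of L and G then leave, for a flask with its G in quickly, 19.2% of L unreached. I take this for birch, and place larch and ash near it.

Test whether one number suffices. The slow feed lasts 8.97 lifetimes of G against the L charged, and the quick one 0.997, so the length of the feed can count. In elm, X stands among G while L is scarce. Replace the fall of [G] in elm over the feed by a straight line down to nothing. An X born at some moment then sees the triangle under that line after its birth, and averaged over the moments of birth this area is the charge over 2 times the feed time over 3, so an X collects on average an exposure 0.702. Take exposure over one plus exposure as the rough share of X moving on, each at 2 more G; the G charge then leaves 28.8% of L unreached in elm. At 80 °C the factor drops to 0.124, and the flat peak then gives 7.08%. My choice is elm.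

The forecast also names elm, with larch 21.5%, ash 24.5%, elm 30%, birch 19%, oak 17% and cedar 13%, on the ground that “Feeding L into G is worst for selectivity”.

The simulation puts elm first with 29.8%, then ash 24.0%, larch 21.7%, birch 18.9%, oak 16.8% and cedar 12.0%. In birch, X ends at 52.7% of the L charged, beside the peak of 56.2%. Put the factor to use once more on cedar, which started cold and was warmed at 6.00 min: 0.124 gives 7.08% and 0.361 gives the birch figure, and cedar's Q.L lies between them at 12.0%.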